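**Two questions.** Two questions stand about this flask, and the earlier runs are what we have to answer them.

| flask | starting material | reagent | remark | time |
|---|---|---|---|---|
| south | 0.30 M | 0.25 M | run made earlier |  |
| north-east | 0.30 M | 0.40 M | run made earlier |  |
| south-west | 0.45 M | 0.18 M | run made earlier |  |
| flask | 0.30 M | 0.180 M |  | 8.0 h |

- south (time / h: target / %, starting material / %): 0.667: 17.7, 30.8; 1.50: 32.0, 17.4; 4.00: 42.2, 4.8; 8.00: 43.0, 0.5
- north-east (time / h: target / %, starting material / %): 0.667: 24.4, 10.9; 1.50: 46.0, 1.4; 4.00: 62.4, 0.7; 8.00: 62.4, 0
- south-west (time / h: target / %, starting material / %): 0.667: 9.6, 58.9; 1.50: 12.5, 50.2; 4.00: 8.0, 34.4; 8.00: 2.8, 25.2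

(readings scatter by 0.5 percentage points)

- when, up to 8.0 h, the flask holds most target
- the amount of target, in percent of the starting material charged, at that time



**Upper bound.** The north-east run, with reagent in excess, reads 62.4% of its starting material at its end. In the flask reagent is the limiting reagent, so we scale that yield by 0.180 M over 0.30 M and get a ceiling of 37.4%.

**Lower bound.** The south-west run has the same reagent charge but more starting material. Its best reading, 12.5% at 1.50 h, equals 18.8% on the flask's charge, and we take that as our floor. For the time we bracket 1.50 h to 4.00 h, where the south run reads 42.2% against its last 43.0%.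

**Tightening.** We divide each run's best target reading by its own ceiling. The south run, with 0.0500 M excess of starting material over reagent, gives 82.7%. The south-west run, with 0.270 M, gives 50.1%. These runs differ in both charges, but we assume that the excess sets this ratio. A straight line at the flask's 0.120 M then gives 72.3%, and this kept share turns the ceiling into our estimate of 27.1%.

**The forecast.** It says 26% at 2.3 h, inside both brackets and below our estimate, reasoning that “Leftover starting material therefore destroys target”.

**The result.** The flask holds most target at 2.67 h, later than forecast, with 24.9%, inside our bracket, a kept share of 66.6%.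

    starting material + reagent → intermediate + by-product (k = 0.260 M⁻¹ min⁻¹)
    starting material + target → side product (k = 0.0531 M⁻¹ min⁻¹)
    target ⇌ isomer of the product (K = 0.481, k = 0.0160 min⁻¹)
    intermediate → target (k = 0.0152 min⁻¹)

**Neighbour flask.** With 0.11 M of reagent, we reckon for the neighbour flask a ceiling of 22.9% and an excess of 0.190 M. The same line gives a kept share of 61.9%, hence 14.2%. The neighbour flask peaks at 12.8% of target.

The runs were computed with constants of no real substance.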